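The numbers in the tables were computed with made-up constants; the scatter is artificial.

The leftover I start from is the target still standing in the west run at 15.0 min, with substrate down to 0.3 %: it keeps falling, and the way it falls is what I want for the new flasks.

| flask | substrate | partner | free catalyst | added ligand | remark | time |
|---|---|---|---|---|---|---|
| west | 0.32 M | 1.5 equiv | 2.3 mol% | 13 mM | run made earlier |  |
| north | 0.32 M | 1.5 equiv | 2.4 mol% | 13 mM | run made earlier |  |
| south-east | 0.32 M | 1.5 equiv | 2.8 mol% | 13 mM | run made earlier |  |
| red | 0.32 M | 1.50 equiv | 2 mol% | 13 mM |  | 20 min |
| amber | 0.32 M | 1.50 equiv | 2.6 mol% | 13 mM |  | 20 min |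
| violet | 0.32 M | 1.50 equiv | 3.4 mol% | 13 mM |  | 20 min |

| run | time / min | target / % | side product / % | catalyst intermediate C / % | substrate / % |
|---|---|---|---|---|---|
| west | 4.00 | 41.1 | 3.9 | 0.5 | 54.8 |
| west | 8.00 | 56.4 | 20.9 | 0.3 | 22.7 |
| west | 12.0 | 54.9 | 40.6 | 0 | 3.7 |
| west | 15.0 | 46.4 | 53.9 | 0.1 | 0.3 |
| west | 20.0 | 34.5 | 66.0 | 0 | 0 |
| north | 4.00 | 42.0 | 4.5 | 0.3 | 52.7 |
| north | 8.00 | 58.2 | 21.5 | 0.5 | 20.0 |
| north | 12.0 | 54.8 | 43.1 | 0.2 | 1.9 |
| north | 15.0 | 44.8 | 53.9 | 0 | 0 |
| north | 20.0 | 33.5 | 66.3 | 0.2 | 0.1 |
| south-east | 1.50 | 21.5 | 0.4 | 0.8 | 76.8 |
| south-east | 3.00 | 39.9 | 2.8 | 0.4 | 56.8 |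
| south-east | 6.00 | 58.8 | 16.0 | 0.2 | 24.4 |
| south-east | 10.0 | 58.8 | 39.5 | 0 | 1.9 |
| south-east | 20.0 | 31.4 | 68.2 | 0.1 | 0 |

(each reading ± 0.3 percentage points)

- the numbers in the tables scatter by 0.3 percentage points (one standard deviation)

- which of these there is most of at the end, counted by the substrate in it, red (target / substrate / catalyst intermediate C / side product)
- which of these there is most of at the end, counted by the substrate in it, amber (target / substrate / catalyst intermediate C / side product)
- which of these there is most of at the end, counted by the substrate in it, violet (target / substrate / catalyst intermediate C / side product)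
- the largest of these amounts at the end, in percent of the substrate charged, red
- the largest of these amounts at the end, in percent of the substrate charged, amber
- the largest of these amounts at the end, in percent of the substrate charged, violet

I build the flask up one process at a time, with the side product at 20 min as my number. With the main step by itself, substrate and partner give target, and that number is zero.

Now I add the loss of target. Write P for target as a fraction of the substrate charged. From 15.0 min to 20.0 min in the west run the reciprocal of P climbs at a rate I call κ, the self-decay constant, 0.149 min⁻¹, and the north run reads 0.151 min⁻¹. A straight reciprocal is the mark of a loss going as P squared, whose time constant stretches as target thins. The start of the south-east run tells this from a first-order loss. At 1.50 min, with target ramped to 21.5 %, κ gives 0.344 % of side product, while a first-order constant read from the same west pair, 0.0593 min⁻¹, gives 0.956 %, and the reading is 0.4 %. With the whole charge present as target from time zero, my number becomes 74.9 %.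

The rest is the catalyst, which takes minutes to make that target. I treat this as a delay τ, the moment at which the whole charge seems to become target at once. The last readings give τ = 7.23 min in the west run and 5.31 min in the south-east run. Those two runs draw τ inversely proportional to the loading less 0.922 % of the substrate, which is a bet on two points. My reckoning then gives side product at 61.5 % in red, 67.6 % in amber and 70.4 % in violet.

The forecast also names side product for red, amber and violet, at 63.5 %, 67.3 % and 70.5 %, on its own grounds: “More catalyst mainly makes the target form earlier, giving it longer to decay.” It stands above my figure for red.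

The flask gives side product in red, amber and violet, at 62.9 %, 67.9 % and 70.8 %, so the forecast holds within its margin.

    target + released group → side product (k = 0.00820 M⁻¹ s⁻¹)
    catalyst intermediate C → free catalyst + target (k = 0.330 s⁻¹)
    partner + free catalyst → catalyst intermediate A (k = 2.20 M⁻¹ s⁻¹)
    free catalyst + added ligand ⇌ idle complex, settled at all times (K = 690 M⁻¹)
    catalyst intermediate B → released group + catalyst intermediate C (k = 95.0 s⁻¹)
    substrate + catalyst intermediate A → catalyst intermediate B (k = 3.50 M⁻¹ s⁻¹)

In red at 20 min, released group stands at 0.119 M beside target at 0.119 M, and κ carried on from 37.1 % gives 3.39 % of target at 200 min, where the flask holds 3.22 %. The asked figure is a stop on a running clock: violet holds 70.8 % of side product at 20 min, against 96.9 % in a run ten times as long, and that gap is mainly because of the length of the run. In the flask like red with 0.8 mol% of free catalyst, 37.3 % of substrate left means an average feed of 0.0313 min⁻¹. That feed against κ times P squared climbs as a hyperbolic tangent toward 45.9 %, reaching 40.3 %. The computed flask holds 37.7 % of target and 24.8 % of side product.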